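**Plan**
- Retrosynthetic cuts, in order: the two aryl–prenyl bonds on ring B; O1–C2 of ring C together with the C2=C3 unsaturation; C4a–C5 of ring A; C4–C4a; and the C2=C3 olefin of the cinnamoyl unit.
- Enabling feature: ring A (C4a, C5, C6, C7, C8, C8a) carries oxygen on C5, C7 and C8a and the carbonyl carbon C4 on C4a. This acylphloroglucinol is the Claisen-folded form of a tetraketide started by the α-methoxycinnamoyl unit (C4, C3, C2, ring B), and the chain is stored as a 4-hydroxy-2-pyrone.
- Forward order: ring B aldehyde, then α-methoxycinnamate (C2=C3), then acylation of the pyrone dianion (C4–C4a), then ring A by Claisen folding (C4a–C5), then ring C by oxa-Michael closure (O1–C2) and dehydrogenation, then twofold Stille prenylation, then MOM removal.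
- The prenyl groups are attached only after the single oxidation, so DDQ never meets them; the two bromines that will carry them pass through the fold as spectators.
- Stereochemistry: the target has no stereocentre. The Z enol ether and the trans flavanone centres are transient and are erased at the flavone stage.

Key step: step 4

Remark: aldol 4 is an unassigned mixture of racemic diastereomers and flavanone 10 is racemic (its SMILES shows the 2R,3R enantiomer of the trans pair); neither affects the target.

**Route**

Step 1
Reactants: 1 3,5-dibromo-4-hydroxybenzaldehyde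
Product: 2 3,5-dibromo-4-(methoxymethoxy)benzaldehyde
Conditions: MOMCl, K2CO3, DMF, 0 °C to rt
Reagents that add atoms: chloromethyl methyl ether, COCCl
Why: Williamson-type O-alkylation of the acidic 2,6-dibromophenoxide by the reactive chloromethyl ether should give the MOM acetal, which withstands every basic step that follows.

Step 2
Reactants: 2 3,5-dibromo-4-(methoxymethoxy)benzaldehyde; 3 methyl methoxyacetate
Product: 5 methyl (Z)-3-[3,5-dibromo-4-(methoxymethoxy)phenyl]-2-methoxyprop-2-enoate, via aldol adduct 4 (not isolated)
Conditions: NaOMe (3 equiv), 3 (4 equiv), THF, 0 °C to rt; aq. NH4Cl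
Reagents that add atoms: none
Why: Aldol condensation of the ester enolate of 3 with the non-enolisable aldehyde, followed by E1cB dehydration of aldol 4, should give the conjugated enol ether ester as the thermodynamically preferred Z isomer (aryl trans to the ester), since reversible methoxide addition equilibrates the geometry.

Step 3
Reactants: 5 methyl (Z)-3-[3,5-dibromo-4-(methoxymethoxy)phenyl]-2-methoxyprop-2-enoate; 6 4-hydroxy-6-methylpyran-2-one
Product: 7 6-[(Z)-4-[3,5-dibromo-4-(methoxymethoxy)phenyl]-3-methoxy-2-oxobut-3-enyl]-4-hydroxypyran-2-one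
Conditions: 6 (3 equiv), LiN(i-Pr)2 (6.1 equiv), THF–DMPU, –78 to –20 °C; then 5, –78 to 0 °C; cold 1 M HCl to pH 3
Reagents that add atoms: none
Why: Claisen-type C-acylation of the 6-methyl carbanion of the pyrone dianion by a methyl ester is an established way to 6-(2-oxoalkyl)-4-hydroxy-2-pyrones; the excess dianion absorbs the acidic proton of the product, and the α-methoxy group makes the enoate a poor Michael acceptor, so attack at the ester carbonyl should prevail.

Step 4
Reactants: 7 6-[(Z)-4-[3,5-dibromo-4-(methoxymethoxy)phenyl]-3-methoxy-2-oxobut-3-enyl]-4-hydroxypyran-2-one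
Product: 9 (Z)-3-[3,5-dibromo-4-(methoxymethoxy)phenyl]-2-methoxy-1-(2,4,6-trihydroxyphenyl)prop-2-en-1-one, via open-chain trioxo ester 8 (not isolated)
Conditions: Mg(OMe)2 (8 equiv), MeOH, 65 °C; then cold 1 M HCl
Reagents that add atoms: none
Why: Methoxide opens the lactone of the magnesium pyronate to the methyl 3,5,7-trioxo ester 8, held as a magnesium enolate chelate; the carbanion of the methylene between the 5- and 7-carbonyls (future C4a) adds to the ester carbonyl (future C5), methoxide leaves, and the cyclic trione enolises to the aromatic ring. The closest known reaction type is the Mg(OMe)2-induced Claisen (Dieckmann-type) cyclisation of 3,5,7-triketo esters and of 6-(2-oxoalkyl)-4-hydroxy-2-pyrones to acylphloroglucinols. Ring A closes in the 6-exo-trig mode, the enolate carbon attacking an ester C=O whose oxygen stays outside the ring. No stereocentre is formed, and the Z enol ether geometry is the thermodynamic one and is carried through. The step needs Claisen rather than aldol folding, since attack of C2 on the 7-carbonyl would give a resorcylate. The 7-carbonyl belongs to an α-methoxy enone and is a weak electrophile, chelation of the 5,7-dioxo unit by the magnesium ion keeps the nucleophilic carbon at C6, and the water-free methoxide medium avoids the ester saponification that would close the Claisen path.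

Step 5
Reactants: 9 (Z)-3-[3,5-dibromo-4-(methoxymethoxy)phenyl]-2-methoxy-1-(2,4,6-trihydroxyphenyl)prop-2-en-1-one
Product: 10 (2R*,3R*)-2-[3,5-dibromo-4-(methoxymethoxy)phenyl]-5,7-dihydroxy-3-methoxy-2,3-dihydrochromen-4-one (racemic trans flavanone)
Conditions: NaOAc, EtOH, reflux
Reagents that add atoms: none
Why: Intramolecular oxa-Michael addition (6-endo-trig) of a 2'-phenoxide to the enone is favoured by the 2',6'-dihydroxy pattern, and the reversible addition with an epimerisable C3 should place the aryl and methoxy groups trans-diequatorial under thermodynamic control, both centres being erased in step 6.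

Step 6
Reactants: 10 (2R*,3R*)-2-[3,5-dibromo-4-(methoxymethoxy)phenyl]-5,7-dihydroxy-3-methoxy-2,3-dihydrochromen-4-one
Product: 11 2-[3,5-dibromo-4-(methoxymethoxy)phenyl]-5,7-dihydroxy-3-methoxychromen-4-one
Conditions: DDQ (1.5 equiv), 1,4-dioxane, reflux
Reagents that add atoms: none
Why: DDQ dehydrogenation of a flavanone to a flavone, by hydride abstraction from C2 of the enol to a 4-hydroxyflavylium ion that loses the C3 proton, should proceed cleanly here because no prenyl group with allylic-benzylic C–H bonds is yet present.

Step 7
Reactants: 11 2-[3,5-dibromo-4-(methoxymethoxy)phenyl]-5,7-dihydroxy-3-methoxychromen-4-one; 12 tributyl(3-methylbut-2-enyl)stannane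
Product: 14 5,7-dihydroxy-3-methoxy-2-[4-(methoxymethoxy)-3,5-bis(3-methylbut-2-enyl)phenyl]chromen-4-one, via monoprenyl bromide 13 (not isolated)
Conditions: 12 (4 equiv), Pd(PPh3)4 (10 mol %), degassed DMF, 100 °C; aq. KF work-up
Reagents that add atoms: none
Why: Twofold Stille coupling, in which each aryl C–Br bond adds oxidatively to zerovalent palladium, the allylic stannane transmetalates and reductive elimination occurs at the less hindered terminus of the allyl ligand, should give the linear 3-methylbut-2-enyl groups under neutral conditions that tolerate the free 5- and 7-hydroxyls.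

Step 8
Reactants: 14 5,7-dihydroxy-3-methoxy-2-[4-(methoxymethoxy)-3,5-bis(3-methylbut-2-enyl)phenyl]chromen-4-one
Product: 15 5,7-dihydroxy-2-[4-hydroxy-3,5-bis(3-methylbut-2-enyl)phenyl]-3-methoxychromen-4-one
Conditions: 2 M aq. HCl (few equiv), MeOH, rt to 40 °C, stopped at full conversion
Reagents that add atoms: none
Why: Acid-catalysed transacetalisation of the MOM aryl ether with methanol, run dilute and near room temperature, should free the phenol before the trisubstituted prenyl alkenes are protonated, which would lead to chroman formation.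

**Compound list**
1 | 3,5-dibromo-4-hydroxybenzaldehyde | O=Cc1cc(Br)c(O)c(Br)c1 | starting material
2 | 3,5-dibromo-4-(methoxymethoxy)benzaldehyde | COCOc1c(Br)cc(C=O)cc1Br | intermediate
3 | methyl methoxyacetate | COCC(=O)OC | starting material
4 | methyl 3-[3,5-dibromo-4-(methoxymethoxy)phenyl]-3-hydroxy-2-methoxypropanoate (aldol adduct, racemic diastereomer mixture, not isolated) | COCOc1c(Br)cc(C(O)C(OC)C(=O)OC)cc1Br | intermediate
5 | methyl (Z)-3-[3,5-dibromo-4-(methoxymethoxy)phenyl]-2-methoxyprop-2-enoate | COCOc1c(Br)cc(/C=C(\OC)C(=O)OC)cc1Br | intermediate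
6 | 4-hydroxy-6-methylpyran-2-one | Cc1cc(O)cc(=O)o1 | starting material
7 | 6-[(Z)-4-[3,5-dibromo-4-(methoxymethoxy)phenyl]-3-methoxy-2-oxobut-3-enyl]-4-hydroxypyran-2-one | O=c1cc(O)cc(CC(=O)/C(OC)=C/c2cc(Br)c(OCOC)c(Br)c2)o1 | intermediate
8 | methyl (Z)-9-[3,5-dibromo-4-(methoxymethoxy)phenyl]-8-methoxy-3,5,7-trioxonon-8-enoate (open-chain trioxo ester, not isolated) | COC(=O)CC(=O)CC(=O)CC(=O)/C(OC)=C/c1cc(Br)c(OCOC)c(Br)c1 | intermediate
9 | (Z)-3-[3,5-dibromo-4-(methoxymethoxy)phenyl]-2-methoxy-1-(2,4,6-trihydroxyphenyl)prop-2-en-1-one | COCOc1c(Br)cc(/C=C(\OC)C(=O)c2c(O)cc(O)cc2O)cc1Br | intermediate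
10 | (2R*,3R*)-2-[3,5-dibromo-4-(methoxymethoxy)phenyl]-5,7-dihydroxy-3-methoxy-2,3-dihydrochromen-4-one (racemic, trans) | O=C1c2c(O)cc(O)cc2O[C@H](c2cc(Br)c(OCOC)c(Br)c2)[C@H]1OC | intermediate
11 | 2-[3,5-dibromo-4-(methoxymethoxy)phenyl]-5,7-dihydroxy-3-methoxychromen-4-one | COc1c(-c2cc(Br)c(OCOC)c(Br)c2)oc2cc(O)cc(O)c2c1=O | intermediate
12 | tributyl(3-methylbut-2-enyl)stannane | CCCC[Sn](CCCC)(CCCC)CC=C(C)C | starting material
13 | 2-[3-bromo-4-(methoxymethoxy)-5-(3-methylbut-2-enyl)phenyl]-5,7-dihydroxy-3-methoxychromen-4-one (monoprenyl bromide, not isolated) | COc1c(-c2cc(Br)c(OCOC)c(CC=C(C)C)c2)oc2cc(O)cc(O)c2c1=O | intermediate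
14 | 5,7-dihydroxy-3-methoxy-2-[4-(methoxymethoxy)-3,5-bis(3-methylbut-2-enyl)phenyl]chromen-4-one | COc1c(-c2cc(CC=C(C)C)c(OCOC)c(CC=C(C)C)c2)oc2cc(O)cc(O)c2c1=O | intermediate
15 | 5,7-dihydroxy-2-[4-hydroxy-3,5-bis(3-methylbut-2-enyl)phenyl]-3-methoxychromen-4-one | COc1c(-c2cc(CC=C(C)C)c(O)c(CC=C(C)C)c2)oc2cc(O)cc(O)c2c1=O | target

**Step count and risks**
Total steps: 8. Longest linear sequence: 8 steps (1 to 15); compounds 3, 6 and 12 enter as purchased materials.

Steps most likely to fail:

Step 7. The allyl ligand may couple through its substituted terminus and give 1,1-dimethylallyl isomers, the second hindered C–Br bond may react incompletely, and the acidic 7-hydroxyl may protonate and consume the prenylstannane. The fallback sets out from 11 and installs the side chains in two stages. Stille coupling with allyltributylstannane (Pd(PPh3)4, DMF, 90 °C), which has no regiochemical ambiguity, should lead through 2-[3-bromo-4-(methoxymethoxy)-5-prop-2-enylphenyl]-5,7-dihydroxy-3-methoxychromen-4-one F1 to 5,7-dihydroxy-3-methoxy-2-[4-(methoxymethoxy)-3,5-bis(prop-2-enyl)phenyl]chromen-4-one F2. Cross-metathesis of F2 with excess 2-methylbut-2-ene (second-generation Grubbs catalyst, CH2Cl2, 40 °C) would then convert both allyl groups into prenyl groups and return to the route at 14.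

Step 3. The carbanion may add in conjugate fashion to the enoate, or the acylation may stall because the acidic product quenches the dianion. The fallback sets out from 5 and changes the acyl donor. Aminolysis with MeNH(OMe)·HCl and AlMe3 (CH2Cl2, 0 °C to rt) should give the Weinreb amide (Z)-3-[3,5-dibromo-4-(methoxymethoxy)phenyl]-N,2-dimethoxy-N-methylprop-2-enamide F3. The dianion of 6 (1.5 equiv, LiN(i-Pr)2, THF, –78 to 0 °C) would add once to F3, and the chelated tetrahedral adduct would release the ketone only on acidic work-up, returning to the route at 7.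

Step 4. Methanolysis of the magnesium pyronate may be slow, so that at the temperature required the open chain also folds the aldol way or the enone is degraded by methoxide. The fallback sets out from 5 and separates chain formation from ring closure. Purchased methyl 3,5-dioxohexanoate is converted into its trianion (LiN(i-Pr)2, 3 equiv, THF, –78 to 0 °C) and acylated at the terminal methyl group by 5, which should give the open-chain trioxo ester 8 directly. Isolated 8 would then be closed with Mg(OMe)2 in methanol at room temperature, where chelation control is strongest, returning to the route at 9. No compound outside the list arises (F0).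

**Further compounds**
F1 | step 7 | 2-[3-bromo-4-(methoxymethoxy)-5-prop-2-enylphenyl]-5,7-dihydroxy-3-methoxychromen-4-one | COc1c(-c2cc(Br)c(OCOC)c(CC=C)c2)oc2cc(O)cc(O)c2c1=O
F2 | step 7 | 5,7-dihydroxy-3-methoxy-2-[4-(methoxymethoxy)-3,5-bis(prop-2-enyl)phenyl]chromen-4-one | COc1c(-c2cc(CC=C)c(OCOC)c(CC=C)c2)oc2cc(O)cc(O)c2c1=O
F3 | step 3 | (Z)-3-[3,5-dibromo-4-(methoxymethoxy)phenyl]-N,2-dimethoxy-N-methylprop-2-enamide | COCOc1c(Br)cc(/C=C(\OC)C(=O)N(C)OC)cc1Br
F0 | step 4 | none | none
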